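Assumption: (R)-but-3-en-2-ol (catalogue chemical, ≥98% ee) is taken as the inexpensive enantiopure starting material; all other materials are achiral and commercial.

**Retrosynthetic overview**
1. The target is the desilylated form of its phenol O-TBS ether. The γ-butyrolactone is the only ring made and is closed last, from a γ,δ-unsaturated acid whose propenyl group is cut back to CH2OH (ozonolysis, reduction, lactonisation).
2. The C2–C3 bond of that acid, carrying both stereocentres, comes from an Ireland–Claisen [3,3] rearrangement of an (R,E)-allylic 3-(3,4,5-trimethoxyphenyl)propanoate. The carbinol stereocentre is relayed through a chair transition state and then excised.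
3. The allylic ester comes from cross-metathesis of 4-allyl-2,6-dimethoxyphenol with the (R)-but-3-en-2-yl ester of 3-(3,4,5-trimethoxyphenyl)propanoic acid.

**Route**

Step 1
Reactants: 1 3-(3,4,5-trimethoxyphenyl)propanoic acid; 2 (R)-but-3-en-2-ol
Product: 3 (R)-but-3-en-2-yl 3-(3,4,5-trimethoxyphenyl)propanoate
Conditions: DCC (1.2 equiv), DMAP (0.1 equiv), CH2Cl2, 0 °C → rt
Reagents that add atoms: none
Why: Steglich esterification acylates the alcohol oxygen without breaking the C–O bond at the stereocentre, so the (R) configuration is carried over unchanged.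

Step 2
Reactants: 3 (R)-but-3-en-2-yl 3-(3,4,5-trimethoxyphenyl)propanoate; 4 4-allyl-2,6-dimethoxyphenol (2.5 equiv)
Product: 5 (2R,3E)-5-(4-hydroxy-3,5-dimethoxyphenyl)pent-3-en-2-yl 3-(3,4,5-trimethoxyphenyl)propanoate
Conditions: Hoveyda–Grubbs II (5 mol%), 1,4-benzoquinone (10 mol%), CH2Cl2, 40 °C
Reagents that add atoms: none
Why: Olefin cross-metathesis of a fast-dimerising allylarene with a hindered secondary allylic ester is selective for the E cross-product, the Ru carbene tolerates the free phenol, benzoquinone suppresses allyl-to-propenyl migration, and the stereocentre is untouched (minor Z isomer removed by chromatography).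

Step 3
Reactants: 5 (2R,3E)-5-(4-hydroxy-3,5-dimethoxyphenyl)pent-3-en-2-yl 3-(3,4,5-trimethoxyphenyl)propanoate
Product: 8 (2R,3S,4E)-3-[4-(tert-butyldimethylsilyloxy)-3,5-dimethoxybenzyl]-2-(3,4,5-trimethoxybenzyl)hex-4-enoic acid, via bis-silyl ketene acetal 6 (not isolated), via silyl ester 7 (not isolated)
Conditions: LDA (2.3 equiv, commercial solution), THF/DMPU 3:1, −78 °C; TBSCl (3.0 equiv), −78 °C → rt, then 60 °C, 3 h; 1 M HCl, THF, rt (work-up)
Reagents that add atoms: tert-butyldimethylsilyl chloride CC(C)(C)[Si](C)(C)Cl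
Why: Ireland–Claisen [3,3]-sigmatropic rearrangement: in THF/DMPU, LDA gives the (Z)-silyl ketene acetal while the phenoxide is silylated in the same pot, and the chair transition state with the carbinol methyl equatorial relays the (R) C–O centre to C3 (S) while the Z-acetal/E-olefin pairing sets C2 (R), the relative configuration that closes to the trans-lactone.

Step 4
Reactants: 8 (2R,3S,4E)-3-[4-(tert-butyldimethylsilyloxy)-3,5-dimethoxybenzyl]-2-(3,4,5-trimethoxybenzyl)hex-4-enoic acid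
Product: 11 (3R,4R)-4-[4-(tert-butyldimethylsilyloxy)-3,5-dimethoxybenzyl]-3-(3,4,5-trimethoxybenzyl)dihydrofuran-2(3H)-one, via aldehyde acid 9 (not isolated), via hydroxy acid 10 (not isolated)
Conditions: O3, CH2Cl2/MeOH 3:1, Sudan Red 7B indicator, −78 °C; NaBH4 (5 equiv), −78 → 0 °C; 2 M HCl to pH 1, rt
Reagents that add atoms: ozone [O-][O+]=O
Why: Ozonolysis with reductive work-up cleaves the only C=C much faster than ozone attacks the trialkoxyarenes, the aldehyde is reduced cold before C3 can epimerise, and the γ-hydroxy acid lactonises on acidification without breaking a bond to either stereocentre (any cis-lactone from Z-olefin or E-ketene-acetal leakage is a separable diastereomer and is removed here by chromatography, not epimerised).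

Step 5
Reactants: 11 (3R,4R)-4-[4-(tert-butyldimethylsilyloxy)-3,5-dimethoxybenzyl]-3-(3,4,5-trimethoxybenzyl)dihydrofuran-2(3H)-one
Product: 12 (3R,4R)-4-(4-hydroxy-3,5-dimethoxybenzyl)-3-(3,4,5-trimethoxybenzyl)dihydrofuran-2(3H)-one (target)
Conditions: TBAF (1.2 equiv), AcOH (1.2 equiv), THF, 0 °C
Reagents that add atoms: none
Why: Fluoride-mediated desilylation of the aryl silyl ether, buffered with acetic acid so the lactone is neither opened nor epimerised (the trans isomer is in any case the thermodynamic one).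

**Compound list**
1 | 3-(3,4,5-trimethoxyphenyl)propanoic acid | COc1cc(CCC(=O)O)cc(OC)c1OC | starting material
2 | (R)-but-3-en-2-ol | C[C@@H](O)C=C | starting material
3 | (R)-but-3-en-2-yl 3-(3,4,5-trimethoxyphenyl)propanoate | C=C[C@@H](C)OC(=O)CCc1cc(OC)c(OC)c(OC)c1 | intermediate
4 | 4-allyl-2,6-dimethoxyphenol | C=CCc1cc(OC)c(O)c(OC)c1 | starting material
5 | (2R,3E)-5-(4-hydroxy-3,5-dimethoxyphenyl)pent-3-en-2-yl 3-(3,4,5-trimethoxyphenyl)propanoate | COc1cc(C/C=C/[C@@H](C)OC(=O)CCc2cc(OC)c(OC)c(OC)c2)cc(OC)c1O | intermediate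
6 | tert-butyl{[(1Z)-1-{[(2R,3E)-5-{4-[(tert-butyldimethylsilyl)oxy]-3,5-dimethoxyphenyl}pent-3-en-2-yl]oxy}-3-(3,4,5-trimethoxyphenyl)prop-1-en-1-yl]oxy}dimethylsilane (bis-silyl Z-ketene acetal) | COc1cc(C/C=C/[C@@H](C)O/C(O[Si](C)(C)C(C)(C)C)=C/Cc2cc(OC)c(OC)c(OC)c2)cc(OC)c1O[Si](C)(C)C(C)(C)C | intermediate
7 | tert-butyldimethylsilyl (2R,3S,4E)-3-[4-(tert-butyldimethylsilyloxy)-3,5-dimethoxybenzyl]-2-(3,4,5-trimethoxybenzyl)hex-4-enoate | COc1cc(C[C@@H](/C=C/C)[C@@H](Cc2cc(OC)c(OC)c(OC)c2)C(=O)O[Si](C)(C)C(C)(C)C)cc(OC)c1O[Si](C)(C)C(C)(C)C | intermediate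
8 | (2R,3S,4E)-3-[4-(tert-butyldimethylsilyloxy)-3,5-dimethoxybenzyl]-2-(3,4,5-trimethoxybenzyl)hex-4-enoic acid | COc1cc(C[C@@H](/C=C/C)[C@@H](Cc2cc(OC)c(OC)c(OC)c2)C(=O)O)cc(OC)c1O[Si](C)(C)C(C)(C)C | intermediate
9 | (2R,3R)-3-[4-(tert-butyldimethylsilyloxy)-3,5-dimethoxybenzyl]-4-oxo-2-(3,4,5-trimethoxybenzyl)butanoic acid | COc1cc(C[C@@H](C=O)[C@@H](Cc2cc(OC)c(OC)c(OC)c2)C(=O)O)cc(OC)c1O[Si](C)(C)C(C)(C)C | intermediate
10 | (2R,3R)-3-[4-(tert-butyldimethylsilyloxy)-3,5-dimethoxybenzyl]-4-hydroxy-2-(3,4,5-trimethoxybenzyl)butanoic acid | COc1cc(C[C@@H](CO)[C@@H](Cc2cc(OC)c(OC)c(OC)c2)C(=O)O)cc(OC)c1O[Si](C)(C)C(C)(C)C | intermediate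
11 | (3R,4R)-4-[4-(tert-butyldimethylsilyloxy)-3,5-dimethoxybenzyl]-3-(3,4,5-trimethoxybenzyl)dihydrofuran-2(3H)-one | COc1cc(C[C@H]2COC(=O)[C@@H]2Cc2cc(OC)c(OC)c(OC)c2)cc(OC)c1O[Si](C)(C)C(C)(C)C | intermediate
12 | (3R,4R)-4-(4-hydroxy-3,5-dimethoxybenzyl)-3-(3,4,5-trimethoxybenzyl)dihydrofuran-2(3H)-one | COc1cc(C[C@H]2COC(=O)[C@@H]2Cc2cc(OC)c(OC)c(OC)c2)cc(OC)c1O | target

**Step count**
Total steps: 5. Longest linear sequence: 5 (1 or 2 → 3 → 5 → 8 → 11 → 12).

**Steps most likely to fail, with fallbacks**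

Step 2 (cross-metathesis). Risks are olefin migration in the allylarene, modest E/Z ratio, and slow turnover of the hindered allylic ester. The fallback sets out from 4 and comes back to the route at 6. Silylate 4 (TBSCl, imidazole, DMF) to tert-butyl(4-allyl-2,6-dimethoxyphenoxy)dimethylsilane F1. Cross-metathesise F1 with the unhindered free alcohol 2 to (2R,3E)-5-[4-(tert-butyldimethylsilyloxy)-3,5-dimethoxyphenyl]pent-3-en-2-ol F2, where E and Z isomers are separable. Esterify F2 with 1 (DCC, DMAP) to (2R,3E)-5-[4-(tert-butyldimethylsilyloxy)-3,5-dimethoxyphenyl]pent-3-en-2-yl 3-(3,4,5-trimethoxyphenyl)propanoate F3. Under the step 3 conditions with only 1.1 equiv LDA and 1.2 equiv TBSCl, F3 gives ketene acetal 6 and the route continues unchanged.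

Step 3 (Ireland–Claisen). Risks are imperfect Z-selective enolisation beside a lithium phenoxide, incomplete phenol silylation, and a lowered diastereomer ratio. The fallback sets out from 4 and 2 and comes back at 12. It moves the [3,3] step to a Johnson–Claisen rearrangement that sets only C4, and installs the second benzyl group afterwards under substrate control. Benzylate 4 (BnBr, K2CO3, acetone) to 5-allyl-2-(benzyloxy)-1,3-dimethoxybenzene F4. Cross-metathesis with 2 gives (2R,3E)-5-[4-(benzyloxy)-3,5-dimethoxyphenyl]pent-3-en-2-ol F5. Heating with triethyl orthoacetate and catalytic propionic acid (140 °C) gives ethyl (3R,4E)-3-[4-(benzyloxy)-3,5-dimethoxybenzyl]hex-4-enoate F6 by the same chair-controlled chirality transfer. Ozonolysis, NaBH4 and acid give (R)-4-[4-(benzyloxy)-3,5-dimethoxybenzyl]dihydrofuran-2(3H)-one F7. LiHMDS (THF, −78 °C) then 3,4,5-trimethoxybenzyl bromide alkylates anti to the C4 substituent to give (3R,4R)-4-[4-(benzyloxy)-3,5-dimethoxybenzyl]-3-(3,4,5-trimethoxybenzyl)dihydrofuran-2(3H)-one F8. Hydrogenolysis (H2, Pd/C, EtOAc) gives 12.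

Step 4 (ozonolysis, reduction, lactonisation). Risks are over-oxidation of the two trioxygenated arenes and epimerisation at C3 through the aldehyde. The fallback sets out from 8 and comes back at 9, replacing ozone with a two-stage osmylation and glycol cleavage. OsO4 (cat.), NMO, NaHCO3 in acetone/H2O converts the sodium salt of 8 into (2R,3R)-3-[4-(tert-butyldimethylsilyloxy)-3,5-dimethoxybenzyl]-4,5-dihydroxy-2-(3,4,5-trimethoxybenzyl)hexanoic acid F9, a mixture of diol diastereomers kept as the carboxylate so it does not lactonise. NaIO4 (pH 7, 0 °C) cleaves the glycol to 9, which is reduced with NaBH4 and acidified as in step 4 to give 11.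

**Further compounds**
F1 | step 2 | tert-butyl(4-allyl-2,6-dimethoxyphenoxy)dimethylsilane | C=CCc1cc(OC)c(O[Si](C)(C)C(C)(C)C)c(OC)c1
F2 | step 2 | (2R,3E)-5-[4-(tert-butyldimethylsilyloxy)-3,5-dimethoxyphenyl]pent-3-en-2-ol | COc1cc(C/C=C/[C@@H](C)O)cc(OC)c1O[Si](C)(C)C(C)(C)C
F3 | step 2 | (2R,3E)-5-[4-(tert-butyldimethylsilyloxy)-3,5-dimethoxyphenyl]pent-3-en-2-yl 3-(3,4,5-trimethoxyphenyl)propanoate | COc1cc(C/C=C/[C@@H](C)OC(=O)CCc2cc(OC)c(OC)c(OC)c2)cc(OC)c1O[Si](C)(C)C(C)(C)C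
F4 | step 3 | 5-allyl-2-(benzyloxy)-1,3-dimethoxybenzene | C=CCc1cc(OC)c(OCc2ccccc2)c(OC)c1
F5 | step 3 | (2R,3E)-5-[4-(benzyloxy)-3,5-dimethoxyphenyl]pent-3-en-2-ol | COc1cc(C/C=C/[C@@H](C)O)cc(OC)c1OCc1ccccc1
F6 | step 3 | ethyl (3R,4E)-3-[4-(benzyloxy)-3,5-dimethoxybenzyl]hex-4-enoate | COc1cc(C[C@@H](/C=C/C)CC(=O)OCC)cc(OC)c1OCc1ccccc1
F7 | step 3 | (R)-4-[4-(benzyloxy)-3,5-dimethoxybenzyl]dihydrofuran-2(3H)-one | COc1cc(C[C@H]2COC(=O)C2)cc(OC)c1OCc1ccccc1
F8 | step 3 | (3R,4R)-4-[4-(benzyloxy)-3,5-dimethoxybenzyl]-3-(3,4,5-trimethoxybenzyl)dihydrofuran-2(3H)-one | COc1cc(C[C@H]2COC(=O)[C@@H]2Cc2cc(OC)c(OC)c(OC)c2)cc(OC)c1OCc1ccccc1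
F9 | step 4 | (2R,3R)-3-[4-(tert-butyldimethylsilyloxy)-3,5-dimethoxybenzyl]-4,5-dihydroxy-2-(3,4,5-trimethoxybenzyl)hexanoic acid (4,5-diol diastereomers) | COc1cc(C[C@@H](C(O)C(C)O)[C@@H](Cc2cc(OC)c(OC)c(OC)c2)C(=O)O)cc(OC)c1O[Si](C)(C)C(C)(C)C
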